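(The data come from a simulation for substances that don't exist, and the scatter is random.)

The closed, stirred vessel held an electrophile, a nucleophile in excess and a solid base, none of it dissolved at the start, and I wanted the part of the electrophile reacted at the end.

| flask | electrophile | nucleophile | solid base | remark | time |
|---|---|---|---|---|---|
| green | 0.30 M | 0.63 M | 0.090 M | run made earlier |  |
| grey | 0.30 M | 0.61 M | 0.090 M | run made earlier |  |
| blue | 0.30 M | 0.84 M | 0.090 M | run made earlier |  |
| south | 0.30 M | 0.540 M | 0.0900 M |  | 3.0 min |
| west | 0.30 M | 0.810 M | 0.0900 M |  | 3.0 min |

| run | time / min | electrophile / % | target / % |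
|---|---|---|---|
| green | 0.250 | 96.7 | 3.2 |
| green | 0.417 | 94.9 | 5.0 |
| green | 0.833 | 89.9 | 10.0 |
| green | 1.50 | 83.6 | 16.8 |
| green | 3.00 | 70.5 | 30.2 |
| grey | 0.250 | 96.6 | 2.9 |
| grey | 0.417 | 95.2 | 4.6 |
| grey | 0.833 | 90.9 | 9.6 |
| grey | 1.50 | 84.3 | 16.5 |
| grey | 3.00 | 71.3 | 29.0 |
| blue | 0.250 | 95.9 | 4.5 |
| blue | 0.833 | 86.6 | 13.0 |
| blue | 1.33 | 80.1 | 18.9 |
| blue | 2.00 | 71.9 | 28.4 |
| blue | 3.00 | 62.4 | 37.2 |

(readings scatter by 0.3 percentage points)

- the earlier runs were read with a standard deviation of 0.3 percentage points
- at the start none of the solid base is in solution

* part of the electrophile that has reacted at the end, south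
* part of the electrophile that has reacted at the end, west
* what raising the concentration of nucleophile from its lowest to its highest value here does to the part of the electrophile that has reacted (changes below 5 percentage points count as none) (no change / it rises / it falls)

From blue, where the electrophile fell to 62.4% at 3.00 min, I took the nucleophile averaged over the run and read 0.201 /M/min for the second-order coefficient, the fraction of the electrophile lost per minute for each mole per litre of nucleophile. Green, with less nucleophile, read 0.199 /M/min, so I carried the first value.

In the first instants this coefficient gave 3.16% of target in green at 0.250 min, and the reading was 3.2%, so the green readings showed no lag. Through the middle I reckoned the electrophile as nearly pseudo-first-order, with the nucleophile, in excess, falling from its charge. Near the end there is a mark to watch: the base charge equals 30.0% of the electrophile charged. Green was read at 29.5% reacted at 3.00 min, below the mark, while blue was read at 37.6% at 3.00 min, past it, and the coefficients read from these two runs still matched.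

I then solved both ends and joined them. Holding the nucleophile at its charge gave the upper end, and holding it at its charge less what that conversion consumes gave the lower end. For south the two estimates were 27.7% and 24.0%, with a mean of 25.9%. For west they were 38.6% and 34.2%, with a mean of 36.4%. That is a rise of 10 percentage points, beyond the 5 points that counts.

The forecast, reading “simple second-order behaviour”, gave 26% and 36%, and it rises. The simulation gave 26.1% for south and 36.4% for west: it rises, by 10 points.

    acid set free + free base ⇌ salt of the base, settled at all times (K = 1.10 × 10⁵ /M)
    electrophile + nucleophile → acid set free + target (k = 0.00340 /M/s)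
    crystals ⇌ acid set free, rate k3*(cs3 - [acid set free]) while solid is left; crystals form when [acid set free] > cs3 (solubility = 12.0 mM, k = 0.0510 /s)
    solid base ⇌ free base, rate k4*(cs4 - [free base]) while solid is left; crystals form when [free base] > cs4 (solubility = 0.0980 M, k = 0.0700 /s)
    acid set free → by-product carried off (k = 0.00730 /s)
    nucleophile + acid set free ⇌ protonated nucleophile, settled at all times (K = 620 /M)

Neither flask had come to rest. West still held 64% of its electrophile at 3.0 min, and with 83% of its nucleophile left, the coefficient gives a half-life of 5.15 min, longer than the run. Ten times the time takes south to 81.0% and west to 94.0%, a further 58 points in west. By 30.0 min west holds 5.95% of its electrophile.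

For the neighbour of west charged with 1.4 M of nucleophile, the coefficient gives ends of 56.9% and 52.3%, with a mean of 54.6%. The simulation gave 54.1%.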